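(The earlier runs and the new flask were computed with made-up constants, and the scatter is random.)

- Of the 4 questions, the last asks what free base does, so I looked for one number saying whether free base matters here.

| flask | electrophile | nucleophile | free base | remark | time |
|---|---|---|---|---|---|
| dawn | 0.020 M | 0.022 M | 0.024 M | run made earlier |  |
| noon | 0.020 M | 0.022 M | 0.040 M | run made earlier |  |
| spring | 0.020 M | 0.022 M | 0.087 M | run made earlier |  |
| cedar | 0.020 M | 0.0220 M | 0.0220 M |  | 4.0 h |
| elm | 0.020 M | 0.0220 M | 0.0440 M |  | 4.0 h |
| oak | 0.020 M | 0.0220 M | 0.0880 M |  | 4.0 h |

| run | time / h | electrophile / % | product / % |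
|---|---|---|---|
| dawn | 0.333 | 82.9 | 8.7 |
| dawn | 0.667 | 71.5 | 13.8 |
| dawn | 1.00 | 62.9 | 19.2 |
| dawn | 2.00 | 50.9 | 29.6 |
| dawn | 4.00 | 41.1 | 41.1 |
| noon | 0.833 | 67.1 | 17.2 |
| noon | 1.50 | 55.7 | 25.3 |
| noon | 2.50 | 46.9 | 32.7 |
| noon | 3.00 | 43.8 | 36.2 |
| noon | 4.00 | 39.9 | 40.4 |
| spring | 0.833 | 65.9 | 16.8 |
| spring | 1.50 | 55.7 | 24.6 |
| spring | 2.50 | 46.7 | 33.0 |
| spring | 3.00 | 43.5 | 35.9 |
| spring | 4.00 | 39.9 | 41.7 |

(scatter of a reading: 0.5 percentage points)

- part of the electrophile that has reacted at the end, cedar
- part of the electrophile that has reacted at the end, elm
- part of the electrophile that has reacted at the end, oak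
- what raising the concentration of free base from its lowest to its highest value here does to the part of the electrophile that has reacted (changes below 5 percentage points count as none) (it rises / it falls / no change)

- what has gone from electrophile into another species counts as reacted, even if it can come back

- I counted turnovers: if each product formed cost one free base, how many times over would each free base have served by the end?
- That load is the product, as a fraction of the electrophile charged, divided by the equivalents of free base. For cedar, dawn's product of 41.1% over 1.10 equivalents gives a load of 0.374.
- A load below one means that, on this count, the free base charged in cedar covers the product I expected by the end, so I did not expect free base to be the limiting reagent there.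
- From dawn to spring the load fell from 0.343 to 0.0959, while the reacted part went from 58.9% to 60.1%. That shift of 1.2 percentage points is less than the margin of 5 points.
- So I took 58.9% for cedar, 60.1% for elm and oak, and no change for the trend.
- One number was not enough for the level, though. The load speaks of free base, but the level is borrowed from runs with nucleophile at 0.022 M in each.
- The forecast gave 58.5%, 60%, 60% and no change, on the ground that "a near fourfold change in base does almost nothing"; its cedar figure stood just below mine.
- The flasks gave 59.2% for cedar, 59.6% for elm and 60.3% for oak, a change of 1.1 points, so the trend was no change.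

    electrophile + nucleophile → acid set free + product (k = 0.00380 L mol⁻¹ s⁻¹)
    nucleophile + acid set free ⇌ protonated nucleophile, settled at all times (K = 2800 L mol⁻¹)
    acid set free + free base ⇌ salt of the base, settled at all times (K = 46.0 L mol⁻¹)
    acid set free + free base ⇌ idle adduct, settled at all times (K = 76.0 L mol⁻¹)
    electrophile ⇌ dormant form (K = 0.430, k = 9.10 × 10⁻⁵ s⁻¹)
    acid set free → by-product carried off (k = 1.60 × 10⁻⁵ s⁻¹)

- Counted with cedar's own product of 40.0%, the load was 0.364, and 96% of cedar's free base was still free. A neighbour flask is elm with nucleophile cut to 0.440 equiv, its other charges and time held. Its load of 0.0857 is lower than elm's 0.184, yet its reacted part stood at 43.7% against elm's 59.6%.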